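The benzene ring of the dihydrobenzofuran is built last. Read backwards, it hides a ketone: C7a is the carbonyl carbon, already bound to O1 as the enol ether of the dihydrofuran ring (O1–C2–C3–C3a–C7a), and C3a and C7 are its two α-carbons; C4–C5–C6, oxygenated at C4 and C6, are a malonyl piece. A single [3+3] annulation with malonyl dichloride should therefore forge C3a–C4 and C6–C7 and aromatise, leaving only C5 open for the isobutyryl group. The precursor is an (R)-isopropenyl dihydrofuran whose enol-ether carbon carries a two-carbon tether to an O-protected 6-ethyl-4-hydroxy-5-methyl-2-pyranone, assembled by B-alkyl Suzuki coupling of a lactone enol phosphate.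

Key step: step 10

Remark on the chemistry: the target SMILES encodes (R) at C2 (O1 > isopropenyl > C3 > H), the configuration bought with 1; the pyranone 4-oxygen is carried as a 2-(trimethylsilyl)ethyl (TMSE) ether in place of a methyl ether, because fluoride frees it at room temperature, whereas SN2 demethylation would need hot nucleophilic base on a methylene-bridged acylphloroglucinol prone to retro-Michael scrambling and Lewis acids would open the allylic C2–O1 bond; skeleton and bond construction are unaffected.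

Step 1
Reactants: 1 (R)-5-oxotetrahydrofuran-2-carboxylic acid
Product: 3 (R)-5-acetyldihydrofuran-2(3H)-one, via acid chloride 2 (not isolated)
Conditions: (COCl)2, cat. DMF, CH2Cl2, 0 °C → rt, evaporate; Me2CuLi (1.1 equiv), Et2O, −78 °C
Reagents that add atoms: lithium dimethylcuprate, [Li+].C[Cu-]C
Why: Acid chloride formation followed by Gilman cuprate acylation should stop at the methyl ketone, because at −78 °C the cuprate adds to neither ketone nor lactone and is too weakly basic to enolise the oxygen-bearing stereocentre, which is thus carried over unchanged from purchased 1.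

Step 2
Reactants: 3 (R)-5-acetyldihydrofuran-2(3H)-one
Product: 4 (R)-5-(prop-1-en-2-yl)dihydrofuran-2(3H)-one
Conditions: Zn, CH2Br2, TiCl4, THF/CH2Cl2, 0 °C → rt
Reagents that add atoms: dibromomethane, BrCBr
Why: Takai–Lombardo methylenation: the non-basic zinc–titanium methylene reagent should convert the ketone into the isopropenyl group without epimerising the adjacent stereocentre and does not olefinate the lactone carbonyl.

Step 3
Reactants: 4 (R)-5-(prop-1-en-2-yl)dihydrofuran-2(3H)-one
Product: 5 diphenyl (R)-5-(prop-1-en-2-yl)-4,5-dihydrofuran-2-yl phosphate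
Conditions: KN(SiMe3)2 added to 4 and (PhO)2P(O)Cl, DMPU, THF, −78 °C; used crude
Reagents that add atoms: diphenyl chlorophosphate, O=P(Cl)(Oc1ccccc1)Oc1ccccc1
Why: Ketene acetal phosphate formation by O-phosphorylation of the kinetic lactone enolate: deprotonation occurs only α to the carbonyl, so the double bond is fixed between the future C7a and C3a and the stereocentre is not touched.

Step 4
Reactants: 6 pentan-3-one
Product: 7 3-(trimethylsilyloxy)pent-2-ene (E/Z mixture)
Conditions: LiN(i-Pr)2, THF, −78 °C; Me3SiCl, −78 °C → rt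
Reagents that add atoms: chlorotrimethylsilane, C[Si](C)(C)Cl
Why: Kinetic enolate O-silylation of a symmetrical ketone poses no regiochemical question, and the enol-ether geometry is irrelevant because it disappears in the pyranone.

Step 5
Reactants: 7 3-(trimethylsilyloxy)pent-2-ene; 8 malonyl dichloride
Product: 9 6-ethyl-4-hydroxy-5-methyl-2H-pyran-2-one
Conditions: Et2O, −78 °C → rt
Reagents that add atoms: none
Why: Effenberger pyranone synthesis: the silyl enol ether is C-acylated by one acid chloride and the liberated enol oxygen closes onto the second, which places ethyl at C6 and methyl at C5 of the 4-hydroxy-2-pyranone.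

Step 6
Reactants: 9 6-ethyl-4-hydroxy-5-methyl-2H-pyran-2-one
Product: 10 3-bromo-6-ethyl-4-hydroxy-5-methyl-2H-pyran-2-one
Conditions: NBS, CH2Cl2, rt, dark
Reagents that add atoms: N-bromosuccinimide, O=C1CCC(=O)N1Br
Why: Electrophilic bromination of the enolised 1,3-dicarbonyl unit should occur only at C3, the single unsubstituted and most nucleophilic ring carbon.

Step 7
Reactants: 10 3-bromo-6-ethyl-4-hydroxy-5-methyl-2H-pyran-2-one
Product: 11 3-bromo-6-ethyl-5-methyl-4-[2-(trimethylsilyl)ethoxy]-2H-pyran-2-one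
Conditions: Me3SiCH2CH2OH, PPh3, DIAD, THF, 0 °C → rt
Reagents that add atoms: 2-(trimethylsilyl)ethanol, C[Si](C)(C)CCO
Why: Mitsunobu O-alkylation of the strongly acidic 4-hydroxypyranone with a primary alcohol should give the 4-alkoxy-2-pyranone, the usual site of Mitsunobu alkylation in this heterocycle, and installs a fluoride-labile mask that is inert to acid chlorides.

Step 8
Reactants: 11 3-bromo-6-ethyl-5-methyl-4-[2-(trimethylsilyl)ethoxy]-2H-pyran-2-one
Product: 12 3-ethenyl-6-ethyl-5-methyl-4-[2-(trimethylsilyl)ethoxy]-2H-pyran-2-one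
Conditions: Bu3SnCH=CH2, Pd(PPh3)4 (5 mol%), toluene, 100 °C
Reagents that add atoms: tributyl(vinyl)stannane, C=C[Sn](CCCC)(CCCC)CCCC
Why: Stille coupling of the electron-poor vinylic bromide runs under neutral conditions that neither hydrolyse the pyranone nor cleave the silylethyl ether.

Step 9
Reactants: 12 3-ethenyl-6-ethyl-5-methyl-4-[2-(trimethylsilyl)ethoxy]-2H-pyran-2-one; 5 diphenyl (R)-5-(prop-1-en-2-yl)-4,5-dihydrofuran-2-yl phosphate
Product: 14 (R)-6-ethyl-5-methyl-3-{2-[5-(prop-1-en-2-yl)-4,5-dihydrofuran-2-yl]ethyl}-4-[2-(trimethylsilyl)ethoxy]-2H-pyran-2-one, via B-alkyl-9-BBN borane 13 (not isolated)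
Conditions: 9-BBN, THF, 0 °C → rt; then 3 M aq K3PO4, 5, Pd(PPh3)4 (5 mol%), DMF, 50 °C; Et3N-deactivated silica
Reagents that add atoms: none
Why: Anti-Markovnikov hydroboration of the vinyl group (the only alkene present when 9-BBN is active) and B-alkyl Suzuki–Miyaura coupling of borane 13 with the ketene acetal phosphate, a reaction class established for lactone-derived enol phosphates, should join the two halves under basic conditions and place the enol-ether double bond regiospecifically inside the ring without touching the stereocentre.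

Step 10
Reactants: 14 (R)-6-ethyl-5-methyl-3-{2-[5-(prop-1-en-2-yl)-4,5-dihydrofuran-2-yl]ethyl}-4-[2-(trimethylsilyl)ethoxy]-2H-pyran-2-one; 8 malonyl dichloride
Product: 17 (R)-3-{[4,6-dihydroxy-2-(prop-1-en-2-yl)-2,3-dihydrobenzofuran-7-yl]methyl}-6-ethyl-5-methyl-4-[2-(trimethylsilyl)ethoxy]-2H-pyran-2-one, via β-oxo acid chloride 15 (not isolated), via dienylketene 16 (not isolated)
Conditions: 14 added over 2 h to 8 (1.2 equiv) and 2,6-di-tert-butyl-4-methylpyridine (2.5 equiv), CH2Cl2 (0.01 M), −40 °C → rt, then 40 °C; aq NaHCO3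
Reagents that add atoms: none
Why: Proposed new method: the enol-ether carbon C3a of 14 should be C-acylated by one acid chloride of 8 (forming C3a–C4, as enol ethers are by reactive acid chlorides), and the β-oxo acid chloride 15 should then lose HCl to an acylketene whose C4 carbonyl accepts a proton from the C7 methylene (a base-relayed 1,5-shift through the vinylogous ester), giving dienylketene 16. The single ring is closed by thermal disrotatory 6π-electrocyclisation of 16, which joins ketene carbon C6 to C7 in an all-carbon six-membered array, and the cyclohexadienone so formed enolises at once to the arene, O1 becoming its third oxygen. The closest known chemistry is the Effenberger reaction of malonyl dichloride with enol ethers and silyl enol ethers, which gives 4-hydroxy-2-pyranones when the enol oxygen can acylate (step 5) and α,α′-diacylated six-membered 1,3-diketones when it cannot, together with the dienylketene-to-phenol closure of the Danheiser benzannulation; their use to aromatise a cyclic enol ether is not documented. No stereocentre is created, and the one at C2 is two bonds away from any carbon that changes hybridisation and meets only a hindered pyridine base, so it should survive. The step needs carbon acylation twice (C3a, then C7) and no reaction elsewhere: O1 is already alkylated and could acylate only through an oxonium ion, C3a is the sole nucleophilic enol-ether carbon, the tethered ketene reaches C7 but no other carbon through a six-membered transition state, the pyranone has no free hydroxyl or unsubstituted ring carbon, and the base keeps HCl from the enol ether, the isopropenyl group and the allylic C2–O1 bond.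

Step 11
Reactants: 17 (R)-3-{[4,6-dihydroxy-2-(prop-1-en-2-yl)-2,3-dihydrobenzofuran-7-yl]methyl}-6-ethyl-5-methyl-4-[2-(trimethylsilyl)ethoxy]-2H-pyran-2-one
Product: 19 (R)-3-{[4,6-dihydroxy-5-(2-methylpropanoyl)-2-(prop-1-en-2-yl)-2,3-dihydrobenzofuran-7-yl]methyl}-6-ethyl-5-methyl-4-[2-(trimethylsilyl)ethoxy]-2H-pyran-2-one, via bis(bromomagnesium) phenoxide 18 (not isolated)
Conditions: EtMgBr (2.0 equiv), toluene/Et2O, −20 → 0 °C; i-PrCOCl (1.1 equiv), toluene, 0 °C → rt; aq NH4Cl
Reagents that add atoms: isobutyryl chloride, CC(C)C(=O)Cl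
Why: Magnesium-phenoxide-directed ortho C-acylation (a chelation-controlled Friedel–Crafts acylation that needs no Lewis or Brønsted acid): the acid chloride bound to magnesium is delivered to C5, the only unsubstituted ring carbon and ortho to both phenoxides, while phenol deprotonation by the Grignard reagent outruns addition to the pyranone and the allylic C2–O1 bond, isopropenyl group and silylethyl ether never meet acid.

Step 12
Reactants: 19 (R)-3-{[4,6-dihydroxy-5-(2-methylpropanoyl)-2-(prop-1-en-2-yl)-2,3-dihydrobenzofuran-7-yl]methyl}-6-ethyl-5-methyl-4-[2-(trimethylsilyl)ethoxy]-2H-pyran-2-one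
Product: 20 3-{[(2R)-4,6-dihydroxy-5-(2-methylpropanoyl)-2-(prop-1-en-2-yl)-2,3-dihydro-1-benzofuran-7-yl]methyl}-6-ethyl-4-hydroxy-5-methyl-2H-pyran-2-one (CNP0206652.1)
Conditions: Bu4NF (5 equiv), THF, rt; aq NH4Cl
Reagents that add atoms: none
Why: Fluoride-induced β-elimination of the 2-(trimethylsilyl)ethyl group (standard TMSE cleavage) expels the stabilised vinylogous carboxylate of the pyranone at room temperature, conditions that should leave the methylene bridge, the acylphloroglucinol and the C2 stereocentre intact.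

Compound list
1 | (R)-5-oxotetrahydrofuran-2-carboxylic acid | OC(=O)[C@H]1CCC(=O)O1 | starting material
2 | (R)-5-oxotetrahydrofuran-2-carbonyl chloride | O=C(Cl)[C@H]1CCC(=O)O1 | intermediate
3 | (R)-5-acetyldihydrofuran-2(3H)-one | CC(=O)[C@H]1CCC(=O)O1 | intermediate
4 | (R)-5-(prop-1-en-2-yl)dihydrofuran-2(3H)-one | C=C(C)[C@H]1CCC(=O)O1 | intermediate
5 | diphenyl (R)-5-(prop-1-en-2-yl)-4,5-dihydrofuran-2-yl phosphate | C=C(C)[C@H]1CC=C(OP(=O)(Oc2ccccc2)Oc2ccccc2)O1 | intermediate
6 | pentan-3-one | CCC(=O)CC | starting material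
7 | 3-(trimethylsilyloxy)pent-2-ene (E/Z mixture) | CC=C(CC)O[Si](C)(C)C | intermediate
8 | malonyl dichloride | O=C(Cl)CC(=O)Cl | starting material
9 | 6-ethyl-4-hydroxy-5-methyl-2H-pyran-2-one | CCc1oc(=O)cc(O)c1C | intermediate
10 | 3-bromo-6-ethyl-4-hydroxy-5-methyl-2H-pyran-2-one | CCc1oc(=O)c(Br)c(O)c1C | intermediate
11 | 3-bromo-6-ethyl-5-methyl-4-[2-(trimethylsilyl)ethoxy]-2H-pyran-2-one | CCc1oc(=O)c(Br)c(OCC[Si](C)(C)C)c1C | intermediate
12 | 3-ethenyl-6-ethyl-5-methyl-4-[2-(trimethylsilyl)ethoxy]-2H-pyran-2-one | C=Cc1c(OCC[Si](C)(C)C)c(C)c(CC)oc1=O | intermediate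
13 | 3-[2-(9-borabicyclo[3.3.1]nonan-9-yl)ethyl]-6-ethyl-5-methyl-4-[2-(trimethylsilyl)ethoxy]-2H-pyran-2-one | CCc1oc(=O)c(CCB2C3CCCC2CCC3)c(OCC[Si](C)(C)C)c1C | intermediate
14 | (R)-6-ethyl-5-methyl-3-{2-[5-(prop-1-en-2-yl)-4,5-dihydrofuran-2-yl]ethyl}-4-[2-(trimethylsilyl)ethoxy]-2H-pyran-2-one | C=C(C)[C@H]1CC=C(CCc2c(OCC[Si](C)(C)C)c(C)c(CC)oc2=O)O1 | intermediate
15 | 3-oxo-3-[(5R)-2-(2-{6-ethyl-5-methyl-2-oxo-4-[2-(trimethylsilyl)ethoxy]-2H-pyran-3-yl}ethyl)-5-(prop-1-en-2-yl)-4,5-dihydrofuran-3-yl]propanoyl chloride | C=C(C)[C@H]1CC(C(=O)CC(=O)Cl)=C(CCc2c(OCC[Si](C)(C)C)c(C)c(CC)oc2=O)O1 | intermediate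
16 | 3-hydroxy-3-[(5R)-2-(2-{6-ethyl-5-methyl-2-oxo-4-[2-(trimethylsilyl)ethoxy]-2H-pyran-3-yl}ethylidene)-5-(prop-1-en-2-yl)dihydrofuran-3(2H)-ylidene]prop-1-en-1-one (dienylketene; alkene geometries not defined) | C=C(C)[C@H]1CC(=C(O)C=C=O)C(=CCc2c(OCC[Si](C)(C)C)c(C)c(CC)oc2=O)O1 | intermediate
17 | (R)-3-{[4,6-dihydroxy-2-(prop-1-en-2-yl)-2,3-dihydrobenzofuran-7-yl]methyl}-6-ethyl-5-methyl-4-[2-(trimethylsilyl)ethoxy]-2H-pyran-2-one | C=C(C)[C@H]1Cc2c(O)cc(O)c(Cc3c(OCC[Si](C)(C)C)c(C)c(CC)oc3=O)c2O1 | intermediate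
18 | bis(bromomagnesium) 4,6-diphenoxide of 17 | C=C(C)[C@H]1Cc2c(O[Mg]Br)cc(O[Mg]Br)c(Cc3c(OCC[Si](C)(C)C)c(C)c(CC)oc3=O)c2O1 | intermediate
19 | (R)-3-{[4,6-dihydroxy-5-(2-methylpropanoyl)-2-(prop-1-en-2-yl)-2,3-dihydrobenzofuran-7-yl]methyl}-6-ethyl-5-methyl-4-[2-(trimethylsilyl)ethoxy]-2H-pyran-2-one | C=C(C)[C@H]1Cc2c(O)c(C(=O)C(C)C)c(O)c(Cc3c(OCC[Si](C)(C)C)c(C)c(CC)oc3=O)c2O1 | intermediate
20 | 3-{[(2R)-4,6-dihydroxy-5-(2-methylpropanoyl)-2-(prop-1-en-2-yl)-2,3-dihydro-1-benzofuran-7-yl]methyl}-6-ethyl-4-hydroxy-5-methyl-2H-pyran-2-one | C=C(C)[C@H]1Cc2c(O)c(C(=O)C(C)C)c(O)c(Cc3c(O)c(C)c(CC)oc3=O)c2O1 | target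

Total step count: 12. Longest linear sequence: 9 steps (steps 4–12, from pentan-3-one 6); the lactone arm (steps 1–3) joins at step 9.

Steps most likely to fail

Step 10 (benzannulation). Acylation may take place at O1 and be followed by loss of the allylic C2–O1 bond, which would collapse the system to a 4-hydroxy-2-pyranone with an opened diene chain. The acylketene may also be intercepted by a second molecule of 14 or by the product phenols, or the sequence may stall after the first acylation because the C7 methylene is not acidic enough. The fallback uses known chemistry only, sets out from pyranone 9 and returns to the route at target 20; the arene is bought and the methylene bridge is made last. Commercial 2-methyl-1-(2,4,6-trihydroxyphenyl)propan-1-one F1 is C-allylated (allyl bromide, aq NaOH, 0 °C) to 2-methyl-1-[2,4,6-trihydroxy-3-(prop-2-en-1-yl)phenyl]propan-1-one F2. Cross-metathesis with 2-methylallyl acetate (second-generation Hoveyda–Grubbs catalyst, CH2Cl2, 40 °C) should give (E)-2-methyl-4-[2,4,6-trihydroxy-3-(2-methylpropanoyl)phenyl]but-2-en-1-yl acetate F3. Tsuji–Trost asymmetric allylic etherification (Pd2(dba)3, DACH-phenyl Trost ligand, Et3N, CH2Cl2) through the phenol para to the acyl group, the most acidic one, should close (R)-1-[4,6-dihydroxy-2-(prop-1-en-2-yl)-2,3-dihydrobenzofuran-5-yl]-2-methylpropan-1-one F4, the ligand enantiomer being chosen to deliver (R). Separately, 9 and CH2=NMe2 I (Eschenmoser's salt) give the Mannich base 3-[(dimethylamino)methyl]-6-ethyl-4-hydroxy-5-methyl-2H-pyran-2-one F5. Warmed with F4 in MeCN, F5 loses dimethylamine to the 3-methylene pyrandione, which alkylates C7 of F4, its only free ring carbon, to give 20.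

Step 9 (hydroboration and B-alkyl Suzuki coupling). The five-membered ketene acetal phosphate may decompose or hydrolyse before oxidative addition to zerovalent palladium, borane 13 may protodeboronate, and the enol ether may hydrolyse on isolation. The fallback sets out from lactone 4 and borane 13 and returns at 14, reaching the enol ether through a ketone instead of a cross-coupled enol derivative. Lactone 4 is opened with Me2AlSPh (from AlMe3 and PhSH, CH2Cl2, 0 °C) and silylated in the same flask (Et3SiOTf, 2,6-lutidine) to S-phenyl (R)-5-methyl-4-(triethylsilyloxy)hex-5-enethioate F6. Liebeskind–Srogl coupling of F6 with 13 (Pd2(dba)3, tri(2-furyl)phosphine, copper thiophene-2-carboxylate CuO2CC4H3S, Cs2CO3, THF) should give the ketone 6-ethyl-5-methyl-3-[(6R)-7-methyl-3-oxo-6-(triethylsilyloxy)oct-7-en-1-yl]-4-[2-(trimethylsilyl)ethoxy]-2H-pyran-2-one F7. PPTS in MeOH removes the silyl ether and closes the cyclic methyl ketal 6-ethyl-3-{2-[(5R)-2-methoxy-5-(prop-1-en-2-yl)tetrahydrofuran-2-yl]ethyl}-5-methyl-4-[2-(trimethylsilyl)ethoxy]-2H-pyran-2-one F8. Me3SiOTf and i-Pr2NEt (CH2Cl2, −20 °C) then eliminate methanol to the endocyclic enol ether 14.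

Step 11 (C5 acylation). The phenoxides may be acylated on oxygen instead of at C5, or the Grignard base may add to the pyranone. The fallback sets out from 17 and returns at 19, going through the esters on purpose and moving the acyl group afterwards. Both phenols of 17 are esterified (isobutyric anhydride, pyridine, DMAP) to (2R)-7-({6-ethyl-5-methyl-2-oxo-4-[2-(trimethylsilyl)ethoxy]-2H-pyran-3-yl}methyl)-2-(prop-1-en-2-yl)-2,3-dihydrobenzofuran-4,6-diyl bis(2-methylpropanoate) F9. Photo-Fries rearrangement (254 nm, degassed MeCN) should move one acyl group to C5, the only ortho position bearing hydrogen (both para positions are substituted), giving (2R)-7-({6-ethyl-5-methyl-2-oxo-4-[2-(trimethylsilyl)ethoxy]-2H-pyran-3-yl}methyl)-4-hydroxy-5-(2-methylpropanoyl)-2-(prop-1-en-2-yl)-2,3-dihydrobenzofuran-6-yl 2-methylpropanoate F10 (its 4-O-ester isomer converges). K2CO3 in MeOH removes the remaining ester to give 19.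

Further compounds
F1 | step 10 | 2-methyl-1-(2,4,6-trihydroxyphenyl)propan-1-one (purchased) | CC(C)C(=O)c1c(O)cc(O)cc1O
F2 | step 10 | 2-methyl-1-[2,4,6-trihydroxy-3-(prop-2-en-1-yl)phenyl]propan-1-one | C=CCc1c(O)cc(O)c(C(=O)C(C)C)c1O
F3 | step 10 | (E)-2-methyl-4-[2,4,6-trihydroxy-3-(2-methylpropanoyl)phenyl]but-2-en-1-yl acetate | CC(=O)OC/C(C)=C/Cc1c(O)cc(O)c(C(=O)C(C)C)c1O
F4 | step 10 | (R)-1-[4,6-dihydroxy-2-(prop-1-en-2-yl)-2,3-dihydrobenzofuran-5-yl]-2-methylpropan-1-one | C=C(C)[C@H]1Cc2c(O)c(C(=O)C(C)C)c(O)cc2O1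
F5 | step 10 | 3-[(dimethylamino)methyl]-6-ethyl-4-hydroxy-5-methyl-2H-pyran-2-one | CCc1oc(=O)c(CN(C)C)c(O)c1C
F6 | step 9 | S-phenyl (R)-5-methyl-4-(triethylsilyloxy)hex-5-enethioate | C=C(C)[C@H](O[Si](CC)(CC)CC)CCC(=O)Sc1ccccc1
F7 | step 9 | 6-ethyl-5-methyl-3-[(6R)-7-methyl-3-oxo-6-(triethylsilyloxy)oct-7-en-1-yl]-4-[2-(trimethylsilyl)ethoxy]-2H-pyran-2-one | C=C(C)[C@H](O[Si](CC)(CC)CC)CCC(=O)CCc1c(OCC[Si](C)(C)C)c(C)c(CC)oc1=O
F8 | step 9 | 6-ethyl-3-{2-[(5R)-2-methoxy-5-(prop-1-en-2-yl)tetrahydrofuran-2-yl]ethyl}-5-methyl-4-[2-(trimethylsilyl)ethoxy]-2H-pyran-2-one (both ketal epimers) | C=C(C)[C@H]1CCC(CCc2c(OCC[Si](C)(C)C)c(C)c(CC)oc2=O)(OC)O1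
F9 | step 11 | (2R)-7-({6-ethyl-5-methyl-2-oxo-4-[2-(trimethylsilyl)ethoxy]-2H-pyran-3-yl}methyl)-2-(prop-1-en-2-yl)-2,3-dihydrobenzofuran-4,6-diyl bis(2-methylpropanoate) | C=C(C)[C@H]1Cc2c(OC(=O)C(C)C)cc(OC(=O)C(C)C)c(Cc3c(OCC[Si](C)(C)C)c(C)c(CC)oc3=O)c2O1
F10 | step 11 | (2R)-7-({6-ethyl-5-methyl-2-oxo-4-[2-(trimethylsilyl)ethoxy]-2H-pyran-3-yl}methyl)-4-hydroxy-5-(2-methylpropanoyl)-2-(prop-1-en-2-yl)-2,3-dihydrobenzofuran-6-yl 2-methylpropanoate | C=C(C)[C@H]1Cc2c(O)c(C(=O)C(C)C)c(OC(=O)C(C)C)c(Cc3c(OCC[Si](C)(C)C)c(C)c(CC)oc3=O)c2O1
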